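The pentasubstituted benzene ring (C1'–C6') is treated as the dehydrogenated form of a 5-aryl-4,6-diprenylcyclohexane-1,3-dione. Its mirror plane through C1' and C4' makes the oxygens at C3' and C5' equivalent, so the OH/OMe pattern follows from a single enol etherification. The ring is assembled in one operation by a [3+3] Michael–Claisen annulation: C3 of 6-methylhept-5-en-2-one bonds to the β-carbon of a methyl α-prenyl-β-(benzofuran-2-yl)acrylate (C1'–C2'), and the ketone methyl then acylates on the ester (C4'–C5'). The benzofuran phenol is carried as its base-stable methoxymethyl ether. O-methylation, one dehydrogenation and deprotection finish the synthesis.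

Key step: step 7

Remark: the target has no stereocentre. Stereodescriptors for 13–18 give the relative configuration of racemic or meso material, and any minor diastereomer converges at step 9, where all ring stereocentres are erased.

Step 1
Reactants: 1 2,4-dihydroxybenzaldehyde
Product: 2 2-hydroxy-4-(methoxymethoxy)benzaldehyde
Conditions: MOMCl, K2CO3, acetone, 0 °C to rt
Reagents that add atoms: chloromethyl methyl ether, COCCl
Why: The 2-OH is hydrogen-bonded to the formyl group and less nucleophilic, so Williamson-type O-alkylation should occur at the 4-OH only.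

Step 2
Reactants: 2 2-hydroxy-4-(methoxymethoxy)benzaldehyde; 3 ethyl bromoacetate
Product: 5 ethyl 6-(methoxymethoxy)-1-benzofuran-2-carboxylate, via aryloxyacetate 4 (not isolated)
Conditions: K2CO3, DMF, 90 °C
Reagents that add atoms: none
Why: Williamson O-alkylation of the phenoxide is followed by intramolecular aldol condensation of the ester α-carbon onto the ortho formyl group and dehydration to the furan (Rap–Stoermer-type benzofuran synthesis).

Step 3
Reactants: 5 ethyl 6-(methoxymethoxy)-1-benzofuran-2-carboxylate
Product: 6 [6-(methoxymethoxy)-1-benzofuran-2-yl]methanol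
Conditions: LiAlH4, THF, 0 °C
Reagents that add atoms: none
Why: Hydride reduction of the ester to the primary alcohol should leave the acetal and the benzofuran untouched.

Step 4
Reactants: 6 [6-(methoxymethoxy)-1-benzofuran-2-yl]methanol
Product: 7 6-(methoxymethoxy)-1-benzofuran-2-carbaldehyde
Conditions: MnO2, CH2Cl2, rt
Reagents that add atoms: none
Why: MnO2 oxidizes the activated heteroaryl carbinol selectively to the aldehyde without over-oxidation.

Step 5
Reactants: 8 trimethyl phosphonoacetate; 9 prenyl bromide
Product: 10 methyl 2-(dimethoxyphosphoryl)-5-methylhex-4-enoate (racemic)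
Conditions: NaH, THF, 0 °C to rt (8 in slight excess)
Reagents that add atoms: none
Why: The sodium salt of the phosphonoacetate undergoes SN2 alkylation at the primary allylic bromide, the slight excess of 8 limiting dialkylation; the new stereocentre is racemic and is destroyed in step 6.

Step 6
Reactants: 7 6-(methoxymethoxy)-1-benzofuran-2-carbaldehyde; 10 methyl 2-(dimethoxyphosphoryl)-5-methylhex-4-enoate
Product: 11 methyl (E)-2-{[6-(methoxymethoxy)-1-benzofuran-2-yl]methylidene}-5-methylhex-4-enoate
Conditions: NaH, THF, 0 °C to rt
Reagents that add atoms: none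
Why: Horner–Wadsworth–Emmons olefination of the aromatic aldehyde with the α-alkyl phosphonate anion should give the trisubstituted acrylate with aryl trans to the ester (E), and the alkene geometry is lost in step 7 in any case.

Step 7
Reactants: 11 methyl (E)-2-{[6-(methoxymethoxy)-1-benzofuran-2-yl]methylidene}-5-methylhex-4-enoate; 12 6-methylhept-5-en-2-one
Product: 14 meso all-trans 5-[6-(methoxymethoxy)-1-benzofuran-2-yl]-4,6-bis(3-methylbut-2-enyl)cyclohexane-1,3-dione, via keto ester 13 (not isolated)
Conditions: 12 (3 equiv), KOtBu (2.5 equiv), THF, 0 °C to rt; then 1 M HCl (aq.), 0 °C, to pH 4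
Reagents that add atoms: none
Why: tert-Butoxide equilibrates the two enolates of 12; the internal enolate (C3) adds reversibly to the β-carbon of 11 (bond C1'–C2'), proton transfer gives the methyl-side enolate of keto ester 13, this acylates on the methyl ester with loss of methoxide (bond C4'–C5'), and deprotonation of the new 1,3-dione at C2 makes the sequence irreversible. The closest known reaction type is the alkoxide-mediated consecutive Michael–Claisen [3+3] annulation of methyl ketones with α,β-unsaturated esters, used here with a more hindered α-alkyl-β-aryl acrylate. The carbocycle closes in a 6-(enolendo)-exo-trig Claisen condensation. C4 and C6 are epimerizable α-carbons set under thermodynamic control by enolization in 13 and 14, so both prenyl groups should settle equatorial and trans to the equatorial aryl group at C5, whose configuration is thereby fixed relative to them (meso, all-trans). The step needs Michael addition through C3 and not C1 of the ketone: the more substituted enolate is favoured at equilibrium, and because the Michael step is reversible the adduct that can close through an unhindered CH3 enolate should be drained faster than the regioisomeric adduct, which would have to close through a hindered secondary carbon (Curtin–Hammett), while the excess of 12 keeps enolate exchange fast.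

Step 8
Reactants: 14 meso all-trans 5-[6-(methoxymethoxy)-1-benzofuran-2-yl]-4,6-bis(3-methylbut-2-enyl)cyclohexane-1,3-dione
Product: 15 rac-(4S,5S,6R)-3-methoxy-5-[6-(methoxymethoxy)-1-benzofuran-2-yl]-4,6-bis(3-methylbut-2-enyl)cyclohex-2-en-1-one (4,5-trans, 5,6-trans)
Conditions: TMSCHN2, MeOH/toluene, 0 °C to rt
Reagents that add atoms: trimethylsilyldiazomethane, C[Si](C)(C)C=[N+]=[N-]
Why: Diazomethane released in the flask O-methylates the acidic enol without C-methylation, and because the two carbonyl groups of meso 14 are enantiotopic only one constitutional vinylogous ester can form, as a racemate.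

Step 9
Reactants: 15 rac-(4S,5S,6R)-3-methoxy-5-[6-(methoxymethoxy)-1-benzofuran-2-yl]-4,6-bis(3-methylbut-2-enyl)cyclohex-2-en-1-one
Product: 19 5-methoxy-3-[6-(methoxymethoxy)-1-benzofuran-2-yl]-2,4-bis(3-methylbut-2-enyl)phenol, via selenide 16 (not isolated), via selenoxide 17 (not isolated), via dienone 18 (not isolated)
Conditions: LiN(iPr)2, THF, −78 °C; PhSeCl (1.0 equiv), −78 °C; mCPBA (1.0 equiv), −78 °C; then iPr2NH, −78 °C to rt
Reagents that add atoms: none
Why: Kinetic α'-deprotonation of the vinylogous ester at C6 (Stork–Danheiser-type enolate), selenenylation anti to the C5 aryl group so that selenium is cis to H5, low-temperature oxidation and syn selenoxide elimination into the ring should give the cross-conjugated 4H-dienone, which tautomerizes to the phenol, while the amine traps benzeneselenenic acid before it can add to the prenyl alkenes.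

Step 10
Reactants: 19 5-methoxy-3-[6-(methoxymethoxy)-1-benzofuran-2-yl]-2,4-bis(3-methylbut-2-enyl)phenol
Product: 20 2-[3-hydroxy-5-methoxy-2,6-bis(3-methylbut-2-enyl)phenyl]-1-benzofuran-6-ol (CNP0324103.0)
Conditions: HCl (aq., 2 M), MeOH, rt
Reagents that add atoms: none
Why: Acid-catalysed acetal exchange with methanol cleaves the aryl methoxymethyl ether at room temperature, conditions that should be too mild for cyclization of the C3' hydroxyl onto the neighbouring prenyl group.

Compound list
1 | 2,4-dihydroxybenzaldehyde | O=Cc1ccc(O)cc1O | starting material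
2 | 2-hydroxy-4-(methoxymethoxy)benzaldehyde | COCOc1ccc(C=O)c(O)c1 | intermediate
3 | ethyl bromoacetate | CCOC(=O)CBr | starting material
4 | ethyl 2-[2-formyl-5-(methoxymethoxy)phenoxy]acetate (formed in the flask) | CCOC(=O)COc1cc(OCOC)ccc1C=O | intermediate
5 | ethyl 6-(methoxymethoxy)-1-benzofuran-2-carboxylate | CCOC(=O)c1cc2ccc(OCOC)cc2o1 | intermediate
6 | [6-(methoxymethoxy)-1-benzofuran-2-yl]methanol | OCc1cc2ccc(OCOC)cc2o1 | intermediate
7 | 6-(methoxymethoxy)-1-benzofuran-2-carbaldehyde | O=Cc1cc2ccc(OCOC)cc2o1 | intermediate
8 | trimethyl phosphonoacetate | COC(=O)CP(=O)(OC)OC | starting material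
9 | prenyl bromide (1-bromo-3-methylbut-2-ene) | CC(C)=CCBr | starting material
10 | methyl 2-(dimethoxyphosphoryl)-5-methylhex-4-enoate (racemic) | COC(=O)C(CC=C(C)C)P(=O)(OC)OC | intermediate
11 | methyl (E)-2-{[6-(methoxymethoxy)-1-benzofuran-2-yl]methylidene}-5-methylhex-4-enoate | COC(=O)/C(CC=C(C)C)=C/c1cc2ccc(OCOC)cc2o1 | intermediate
12 | 6-methylhept-5-en-2-one | CC(=O)CCC=C(C)C | starting material
13 | methyl 4-acetyl-3-[6-(methoxymethoxy)-1-benzofuran-2-yl]-7-methyl-2-(3-methylbut-2-enyl)oct-6-enoate (equilibrating mixture of diastereomers, formed in the flask) | COC(=O)C(CC=C(C)C)C(c1cc2ccc(OCOC)cc2o1)C(CC=C(C)C)C(C)=O | intermediate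
14 | meso (4R,5s,6S) all-trans 5-[6-(methoxymethoxy)-1-benzofuran-2-yl]-4,6-bis(3-methylbut-2-enyl)cyclohexane-1,3-dione | O=C1CC(=O)[C@@H](CC=C(C)C)[C@H](c2cc3ccc(OCOC)cc3o2)[C@H]1CC=C(C)C | intermediate
15 | rac-(4S,5S,6R)-3-methoxy-5-[6-(methoxymethoxy)-1-benzofuran-2-yl]-4,6-bis(3-methylbut-2-enyl)cyclohex-2-en-1-one (all-trans) | O=C1C=C(OC)[C@@H](CC=C(C)C)[C@H](c2cc3ccc(OCOC)cc3o2)[C@H]1CC=C(C)C | intermediate
16 | racemic 3-methoxy-5-[6-(methoxymethoxy)-1-benzofuran-2-yl]-4,6-bis(3-methylbut-2-enyl)-6-(phenylselanyl)cyclohex-2-en-1-one, selenium trans to the C5 aryl group and cis to H5 (formed in the flask) | O=C1C=C(OC)[C@@H](CC=C(C)C)[C@H](c2cc3ccc(OCOC)cc3o2)[C@@]1(CC=C(C)C)[Se]c1ccccc1 | intermediate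
17 | selenoxide of 16, mixture of epimers at selenium (formed in the flask) | O=C1C=C(OC)[C@@H](CC=C(C)C)[C@H](c2cc3ccc(OCOC)cc3o2)[C@@]1(CC=C(C)C)[Se](=O)c1ccccc1 | intermediate
18 | racemic 3-methoxy-5-[6-(methoxymethoxy)-1-benzofuran-2-yl]-4,6-bis(3-methylbut-2-enyl)cyclohexa-2,5-dien-1-one (formed in the flask) | O=C1C=C(OC)[C@@H](CC=C(C)C)C(c2cc3ccc(OCOC)cc3o2)=C1CC=C(C)C | intermediate
19 | 5-methoxy-3-[6-(methoxymethoxy)-1-benzofuran-2-yl]-2,4-bis(3-methylbut-2-enyl)phenol | COc1cc(O)c(CC=C(C)C)c(-c2cc3ccc(OCOC)cc3o2)c1CC=C(C)C | intermediate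
20 | 2-[3-hydroxy-5-methoxy-2,6-bis(3-methylbut-2-enyl)phenyl]-1-benzofuran-6-ol | COc1cc(O)c(CC=C(C)C)c(-c2cc3ccc(O)cc3o2)c1CC=C(C)C | target

Total step count: 10. Longest linear sequence: 9 steps (1, 2, 3, 4, 6, 7, 8, 9, 10 from 2,4-dihydroxybenzaldehyde).

Steps most likely to fail

Step 7. The conjugate addition may proceed through the methyl-side enolate of 12, which after ring closure places one prenyl group between the two carbonyl groups. The hindered acrylate may also fail to accept the ketone enolate at all, so that ketone self-condensation takes over. The fallback builds the dione ring first and introduces the prenyl groups afterwards at positions fixed by dianion chemistry; it sets out from 7 and returns at 14. Claisen–Schmidt condensation of 7 with acetone (NaOH, aqueous acetone) should give (E)-4-[6-(methoxymethoxy)-1-benzofuran-2-yl]but-3-en-2-one F1. Michael addition of dimethyl malonate and Claisen ring closure (NaOMe, MeOH, reflux) should give methyl trans-6-[6-(methoxymethoxy)-1-benzofuran-2-yl]-2,4-dioxocyclohexane-1-carboxylate F2. Saponification (NaOH, aqueous) and decarboxylation on buffering with acetic acid to pH 4–5 with gentle warming should give 5-[6-(methoxymethoxy)-1-benzofuran-2-yl]cyclohexane-1,3-dione F3. The dianion of F3 (LiN(iPr)2, 2.2 equiv, THF/HMPA, −78 to 0 °C) should be alkylated by prenyl bromide at C4, trans to the aryl group, giving trans-5-[6-(methoxymethoxy)-1-benzofuran-2-yl]-4-(3-methylbut-2-enyl)cyclohexane-1,3-dione F4. A second dianion alkylation at the unsubstituted C6 under the same conditions should give 14.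

Step 9. The selenoxide may eliminate into the prenyl side chain instead of toward H5, which leaves an exocyclic double bond that does not tautomerize to the arene by itself. The selenium electrophile or the selenenic acid may also add to the prenyl double bonds. The fallback avoids selenium and the oxidation stage and relies on thermodynamic aromatization; it sets out from 15 and returns at 19. The lithium enolate of 15 (LiN(iPr)2, THF, −78 °C) is treated with N-tert-butylbenzenesulfinimidoyl chloride, which dehydrogenates enolates directly at low temperature. The crude product, where the new double bond may lie in the side chain as in 3-methoxy-5-[6-(methoxymethoxy)-1-benzofuran-2-yl]-4-(3-methylbut-2-enyl)-6-(3-methylbut-2-enylidene)cyclohex-2-en-1-one F5, is then warmed with DBU in toluene. Base-mediated isoaromatization (proton shift from C5 to the exocyclic carbon, then dienone–phenol tautomerization) should funnel all dehydrogenated isomers into 19.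

Step 10. Acid may promote cyclization of the C3' hydroxyl onto the adjacent prenyl double bond, or addition of solvent to the prenyl alkenes, in competition with acetal cleavage. The fallback replaces Brønsted-acid solvolysis by amine-buffered silyl transfer through a silyl ether, in which the sensitive phenol is masked while the acetal is cleaved; it sets out from 19 and returns at 20. Treatment of 19 with TMSOTf and 2,2'-bipyridyl (CH2Cl2, 0 °C) should convert the aryl methoxymethyl ether into a trimethylsilyl ether and silylate the free phenol, giving 2-[3-methoxy-2,6-bis(3-methylbut-2-enyl)-5-(trimethylsilyloxy)phenyl]-6-(trimethylsilyloxy)-1-benzofuran F6. Hydrolysis of both silyl ethers with water at rt should then give 20.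

Further compounds
F1 | step 7 | (E)-4-[6-(methoxymethoxy)-1-benzofuran-2-yl]but-3-en-2-one | CC(=O)/C=C/c1cc2ccc(OCOC)cc2o1
F2 | step 7 | methyl trans-6-[6-(methoxymethoxy)-1-benzofuran-2-yl]-2,4-dioxocyclohexane-1-carboxylate (racemic) | COC(=O)[C@@H]1C(=O)CC(=O)C[C@H]1c1cc2ccc(OCOC)cc2o1
F3 | step 7 | 5-[6-(methoxymethoxy)-1-benzofuran-2-yl]cyclohexane-1,3-dione | O=C1CC(=O)CC(c2cc3ccc(OCOC)cc3o2)C1
F4 | step 7 | trans-5-[6-(methoxymethoxy)-1-benzofuran-2-yl]-4-(3-methylbut-2-enyl)cyclohexane-1,3-dione (racemic) | O=C1CC(=O)[C@@H](CC=C(C)C)[C@H](c2cc3ccc(OCOC)cc3o2)C1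
F5 | step 9 | 3-methoxy-5-[6-(methoxymethoxy)-1-benzofuran-2-yl]-4-(3-methylbut-2-enyl)-6-(3-methylbut-2-enylidene)cyclohex-2-en-1-one (racemic, 4,5-trans, exocyclic alkene geometry undefined) | O=C1C=C(OC)[C@@H](CC=C(C)C)[C@H](c2cc3ccc(OCOC)cc3o2)C1=CC=C(C)C
F6 | step 10 | 2-[3-methoxy-2,6-bis(3-methylbut-2-enyl)-5-(trimethylsilyloxy)phenyl]-6-(trimethylsilyloxy)-1-benzofuran | COc1cc(O[Si](C)(C)C)c(CC=C(C)C)c(-c2cc3ccc(O[Si](C)(C)C)cc3o2)c1CC=C(C)C
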